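The tempting reading of the birch and cedar runs is that more reagent simply buys more left-handed product, yet cedar at 10.0 h also holds 11.7% right-handed product, more than the 1.4% in birch.

| flask | left-handed substrate | right-handed substrate | reagent | remark | time |
|---|---|---|---|---|---|
| birch | 0.050 M | 0.050 M | 0.051 M (fed, over 30 min) | run made earlier |  |
| cedar | 0.050 M | 0.050 M | 0.13 M (fed, over 30 min) | run made earlier |  |
| beta | 0.050 M | 0.050 M | 0.0600 M (fed, over 30 min) |  | 10 h |
| gamma | 0.050 M | 0.050 M | 0.100 M (fed, over 30 min) |  | 10 h |
| eta | 0.050 M | 0.050 M | 0.150 M (fed, over 30 min) |  | 10 h |

| run | time / h | left-handed product / % | right-handed product / % | waste / % |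
|---|---|---|---|---|
| birch | 0.500 | 15.8 | 0.4 | 0.8 |
| birch | 1.50 | 35.1 | 1.4 | 2.6 |
| birch | 3.00 | 43.3 | 1.8 | 5.1 |
| birch | 4.00 | 45.4 | 1.8 | 6.5 |
| birch | 6.00 | 48.2 | 1.7 | 9.3 |
| birch | 8.00 | 48.2 | 1.9 | 11.8 |
| birch | 10.0 | 48.6 | 1.4 | 13.9 |
| cedar | 0.500 | 31.7 | 0.3 | 0.1 |
| cedar | 1.50 | 51.8 | 3.8 | 2.4 |
| cedar | 3.00 | 59.5 | 7.7 | 4.7 |
| cedar | 4.00 | 64.1 | 9.0 | 4.6 |
| cedar | 6.00 | 69.1 | 10.4 | 6.2 |
| cedar | 8.00 | 72.9 | 11.2 | 6.6 |
| cedar | 10.0 | 74.6 | 11.7 | 6.9 |

(standard deviation of a reading: 0.3 percentage points)

- reagent is single-handed; left-handed substrate and right-handed substrate are mirror images of each other, charged as a racemate, each of them at the stated concentration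
- "hardly changes" means that all values lie within two and a half points (for a concentration: within two and a half percent of the largest)
- the handed part of reagent does not stay in what it makes, so the products of the two hands are mirror images too

- share of left-handed product in all that became left-handed product or right-handed product or waste for beta, gamma, eta, in this order
- the course of these numbers from the first flask to the last (falls all the way / rises, then falls / rises all the way / falls, then rises / hardly changes)

Take the main step first: reagent and left-handed substrate give left-handed product one to one, and left-handed substrate is half of the substrate charge. Cedar reaches 74.6% left-handed product, so a second process must turn right-handed substrate into left-handed: racemisation. Birch shows a third. Its reagent charge is 0.510 of the substrate charge and its products already account for 49.9% at 6.00 h, yet waste still climbs from 9.3% to 13.9% by 10.0 h, so waste needs no reagent. The fourth step, reagent taking right-handed substrate, does need it.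

Late in a run these are two leaks from the same remaining substrate, so their ratio should follow free reagent. From 3.00 h to 10.0 h in cedar, right-handed product outgrows waste by a factor of 1.82, while free reagent, charge minus products, falls from 0.628 to 0.437 of the substrate charge. Mean free reagent divided by that factor gives 0.293, the balance point: the free reagent, as a fraction of the substrate charge, at which right-handed product and waste grow equally fast. It is a reading from two small differences, each carrying the scatter.

Beta, charged at 0.600, has reagent as the limiting reagent, so waste should lead there, as in birch. Eta, charged at 1.50, keeps 0.500 free even with the whole substrate charge captured, so right-handed product should lead. Gamma, at 1.00, should pass through the balance point, where the two leaks grow equally fast, so this reckoning expects the share to rise, then fall.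

The forecast gives 79.5%, 82% and 78%, rises, then falls, and says: “The optimum therefore lies in between.”

The flasks give 78.8%, 82.0% and 78.0%: rises, then falls.

    achiral form → waste (k = 0.00480 min⁻¹)
    reagent + right-handed substrate → right-handed product (k = 0.0170 M⁻¹ min⁻¹)
    left-handed substrate ⇌ achiral form (K = 0.250, k = 0.00630 min⁻¹)
    reagent → decomposition product (k = 1.50 × 10⁻⁵ min⁻¹)
    reagent + left-handed substrate → left-handed product (k = 0.710 M⁻¹ min⁻¹)
    right-handed substrate ⇌ achiral form (K = 0.250, k = 0.00630 min⁻¹)

In beta, right-handed substrate enters achiral form 12 times as fast as it enters right-handed product at 0.796 h and 960 times as fast at 10.0 h, forward step alone, as reagent falls to 0.643% of its own charge. Against the balance point of 0.293, gamma's free reagent falls from 0.281 at 5.00 h to 0.174 at 10.0 h, and right-handed product gains 1.3 percentage points against 2.3 points for waste, while eta's stands at 0.608 at 10.0 h, and over the same hours right-handed product gains 2.6 points against 1.5 points for waste.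

Readings and results come from a simulation for substances that don't exist; noise was put on by code.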